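**Retrosynthetic overview**

1. Ring labels: arene A–CH2–oxolane B–arene C–arene D–CH2–oxolane E–arene F; each oxolane is numbered O1, C2 (aryl), C3 (CH2OH), C4 (C–OH, arylmethyl), C5 (CH2). The last disconnections are the four O-benzyl ethers and then the C–D biaryl bond (Suzuki–Miyaura) between boronate 16 (rings D, E, F) and bromide 23 (rings A, B, C).
2. In each half the C2 aryl group (ring F or C) and the C3 hydrogen are removed together: Heck arylation of a 3-(hydroxymethyl)-4,5-dihydrofuran with relay to the C3 aldehyde, both centres controlled by the C4 hydroxyl.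
3. Both dihydrofurans come from one ester, 10 (17 is its debrominated form). Its ring is cut at O1–C5 and C3–C4: an enantioselective interrupted Feist–Benary annulation of chloroketone 7 with the enolate of ethyl formylacetate 8.
4. Enabling feature: in ring E the tertiary carbinol C4 lies between C3 and the ring CH2 (C5) bonded to O1, so C4–C5 is a latent α-chloroketone (carbonyl carbon next to CH2Cl) and O1–C2=C3 with its C3 carbon substituent is the enol of a β-formyl ester. The C4 hydroxyl made there then steers C2 and C3.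
5. Ring order: arene D (and A) is bought as homovanillic acid; oxolane E is formed first (and serves as B after debromination); arenes F and C are attached by Heck arylation; the C–D bond is made last.

Key step: step 4

Assumption: the sense of induction of the cinchona squaramide in step 4 cannot be predicted with confidence; the quinidine-derived catalyst is written, and its quinine-derived pseudo-enantiomer is to be used instead if a pilot run shows that it is the one leading to (4S)-10.

**Step 1**
Reactants: 1 2-(4-hydroxy-3-methoxyphenyl)acetic acid (homovanillic acid)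
Product: 2 2-(3-bromo-4-hydroxy-5-methoxyphenyl)acetic acid
Conditions: Br2 (1.05 equiv), AcOH, 15 °C
Reagents that add atoms: bromine, BrBr
Why: Electrophilic aromatic bromination, in which the free phenol directs to its one open ortho position (para is occupied), the future biaryl carbon of ring D.

**Step 2**
Reactants: 2 2-(3-bromo-4-hydroxy-5-methoxyphenyl)acetic acid
Product: 4 2-[4-(benzyloxy)-3-bromo-5-methoxyphenyl]acetic acid, via benzyl ester 3 (not isolated)
Conditions: BnBr (2.4 equiv), K2CO3, DMF, 60 °C; then NaOH, MeOH/H2O, 50 °C; then aq. HCl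
Reagents that add atoms: benzyl bromide, BrCc1ccccc1; sodium hydroxide, [Na+].[OH-]
Why: Williamson ether synthesis (with concurrent esterification) followed by saponification of the benzyl ester, to which the aryl benzyl ether is stable.

**Step 3**
Reactants: 4 2-[4-(benzyloxy)-3-bromo-5-methoxyphenyl]acetic acid
Product: 7 1-[4-(benzyloxy)-3-bromo-5-methoxyphenyl]-3-chloropropan-2-one, via acid chloride 5 (not isolated), via diazoketone 6 (not isolated)
Conditions: (COCl)2, DMF (cat.), CH2Cl2, 0 °C to rt; evaporate; CH2N2 (2.5 equiv), Et2O, 0 °C; then HCl (4 M in dioxane), 0 °C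
Reagents that add atoms: diazomethane, C=[N+]=[N-]; hydrogen chloride, Cl
Why: Acid chloride formation, acylation of diazomethane (first stage of the Arndt–Eistert sequence) and hydrochlorination of the diazoketone (Nierenstein-type) should give the chloromethyl ketone regiospecifically, without touching the benzylic CH2.

**Step 4**
Reactants: 7 1-[4-(benzyloxy)-3-bromo-5-methoxyphenyl]-3-chloropropan-2-one; 8 sodium 3-ethoxy-3-oxoprop-1-en-1-olate (sodium enolate of ethyl formylacetate)
Product: 10 ethyl (4S)-4-{[4-(benzyloxy)-3-bromo-5-methoxyphenyl]methyl}-4-hydroxy-4,5-dihydrofuran-3-carboxylate, via aldol adduct 9 (not isolated)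
Conditions: 8 (1.3 equiv), squaramide of 9-amino-9-deoxy-epi-quinidine and 3,5-bis(trifluoromethyl)aniline (10 mol%), AcOH (20 mol%), CH2Cl2/THF (4:1), −30 to 0 °C
Reagents that add atoms: none
Why: Proposed new method: the acetic acid buffer releases ethyl formylacetate from 8, the quinuclidine nitrogen of the catalyst forms its enolate while the two squaramide N–H bonds bind the ketone oxygen of 7, and the enolate carbon (future C3) adds to the carbonyl carbon (future C4) to give aldol 9 (interrupted Feist–Benary reaction). The formyl enol oxygen (future O1) of 9 then displaces chloride at the CH2Cl carbon (future C5) in a 5-exo-tet closure that forms ring E and pulls the reversible aldol step forward. The closest known reaction type is the cinchona-alkaloid-catalysed enantioselective interrupted Feist–Benary reaction of 1,3-dicarbonyl compounds with α-bromopyruvates and α-sulfonyloxy aryl ketones, and the racemic reaction with simple α-halo ketones is classical; an unactivated dialkyl α-chloroketone with a formylacetate donor has not been shown. The only new stereocentre, the carbinol C4, is controlled by the catalyst, which must tell the CH2Cl flank of the ketone from the CH2Ar flank while it holds both partners. The step needs aldol-before-alkylation chemoselectivity, which the activating α-chlorine on the ketone, the low concentration of free enolate under buffering and the low temperature should secure, and it needs O-closure through the aldehyde enol and not the ester, which the much higher enol content of the formyl group secures. No strong acid is present, so the tertiary hydroxyl should not be lost to give the furan.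

**Step 5**
Reactants: 10 ethyl (4S)-4-{[4-(benzyloxy)-3-bromo-5-methoxyphenyl]methyl}-4-hydroxy-4,5-dihydrofuran-3-carboxylate
Product: 11 (3S)-3-{[4-(benzyloxy)-3-bromo-5-methoxyphenyl]methyl}-4-(hydroxymethyl)-2,3-dihydrofuran-3-ol
Conditions: i-Bu2AlH (3.5 equiv), CH2Cl2, −78 °C; aq. potassium sodium tartrate (KNaC4H4O6) work-up with Et3N; crude product used at once
Reagents that add atoms: none
Why: 1,2-Reduction of the vinylogous carbonate ester with diisobutylaluminium hydride should give the allylic alcohol without touching C4, and the basic work-up and immediate use guard the acid-labile hydroxy enol ether against loss of water to the furan.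

**Step 6**
Reactants: 12 4-iodo-2-methoxyphenol
Product: 13 1-(benzyloxy)-4-iodo-2-methoxybenzene
Conditions: BnBr, K2CO3, acetone, reflux
Reagents that add atoms: benzyl bromide, BrCc1ccccc1
Why: Williamson ether synthesis on the phenol.

**Step 7**
Reactants: 11 (3S)-3-{[4-(benzyloxy)-3-bromo-5-methoxyphenyl]methyl}-4-(hydroxymethyl)-2,3-dihydrofuran-3-ol; 13 1-(benzyloxy)-4-iodo-2-methoxybenzene
Product: 15 (3S,4R,5S)-5-[4-(benzyloxy)-3-methoxyphenyl]-3-{[4-(benzyloxy)-3-bromo-5-methoxyphenyl]methyl}-4-(hydroxymethyl)oxolan-3-ol, via oxolane-3-carbaldehyde 14 (not isolated)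
Conditions: 13 (1.2 equiv), Pd(OAc)2 (5 mol%), n-Bu4NCl, NaHCO3, DMF, 40 °C; then MeOH, NaBH4, 0 °C
Reagents that add atoms: none
Why: Heck arylation of the cyclic enol ether (known for 2,3-dihydrofurans and furanoid glycals) should deliver the aryl group to C2 on the face of the C4 hydroxyl, which can bind palladium, and opposite the larger C4 arylmethyl group, the tertiary C3–palladium species can eliminate only toward a hydrogen of the CH2OH group, and re-addition of the same face-bound palladium hydride (the Heck reaction of an allylic alcohol to a β-aryl aldehyde) places hydrogen on C3 syn to the new aryl group, so that C2 and C3 of ring E are both relayed from C4 in one event before NaBH4 reduces aldehyde 14 in the same flask.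

**Step 8**
Reactants: 15 (3S,4R,5S)-5-[4-(benzyloxy)-3-methoxyphenyl]-3-{[4-(benzyloxy)-3-bromo-5-methoxyphenyl]methyl}-4-(hydroxymethyl)oxolan-3-ol
Product: 16 (3S,4R,5S)-5-[4-(benzyloxy)-3-methoxyphenyl]-3-{[4-(benzyloxy)-3-methoxy-5-(4,4,5,5-tetramethyl-1,3,2-dioxaborolan-2-yl)phenyl]methyl}-4-(hydroxymethyl)oxolan-3-ol
Conditions: B2pin2 (1.3 equiv), PdCl2(dppf) (5 mol%), KOAc, 1,4-dioxane, 85 °C
Reagents that add atoms: bis(pinacolato)diboron, CC1(C)OB(OC1(C)C)B1OC(C)(C)C(C)(C)O1
Why: Miyaura borylation of the ring D bromide, to which the free primary and tertiary hydroxyls and the benzylic oxolane ether are inert under the weak acetate base.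

**Step 9**
Reactants: 10 ethyl (4S)-4-{[4-(benzyloxy)-3-bromo-5-methoxyphenyl]methyl}-4-hydroxy-4,5-dihydrofuran-3-carboxylate
Product: 17 ethyl (4S)-4-{[4-(benzyloxy)-3-methoxyphenyl]methyl}-4-hydroxy-4,5-dihydrofuran-3-carboxylate
Conditions: Pd(OAc)2 (5 mol%), PPh3 (15 mol%), HCO2Na, DMF, 60 °C
Reagents that add atoms: none
Why: Palladium-catalysed hydrodehalogenation with formate as hydride source removes the ring bromine, so that the one enantioselective annulation also supplies ring B with ring A, while the push-pull alkene and the benzyl ether should not be reduced under these homogeneous conditions.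

**Step 10**
Reactants: 17 ethyl (4S)-4-{[4-(benzyloxy)-3-methoxyphenyl]methyl}-4-hydroxy-4,5-dihydrofuran-3-carboxylate
Product: 18 (3S)-3-{[4-(benzyloxy)-3-methoxyphenyl]methyl}-4-(hydroxymethyl)-2,3-dihydrofuran-3-ol
Conditions: i-Bu2AlH (3.5 equiv), CH2Cl2, −78 °C; aq. potassium sodium tartrate (KNaC4H4O6) work-up with Et3N; crude product used at once
Reagents that add atoms: none
Why: The same 1,2-reduction of the vinylogous carbonate ester with diisobutylaluminium hydride as in step 5, with the same precautions.

**Step 11**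
Reactants: 19 2-bromo-6-methoxyphenol
Product: 20 2-bromo-4-iodo-6-methoxyphenol
Conditions: NIS (1.05 equiv), TsOH·H2O (5 mol%), MeCN, 0 °C to rt
Reagents that add atoms: N-iodosuccinimide, O=C1CCC(=O)N1I
Why: Electrophilic aromatic iodination goes para to the phenol hydroxyl, both ortho positions being occupied.

**Step 12**
Reactants: 20 2-bromo-4-iodo-6-methoxyphenol
Product: 21 2-(benzyloxy)-1-bromo-5-iodo-3-methoxybenzene
Conditions: BnBr, K2CO3, acetone, reflux
Reagents that add atoms: benzyl bromide, BrCc1ccccc1
Why: Williamson ether synthesis on the phenol.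

**Step 13**
Reactants: 18 (3S)-3-{[4-(benzyloxy)-3-methoxyphenyl]methyl}-4-(hydroxymethyl)-2,3-dihydrofuran-3-ol; 21 2-(benzyloxy)-1-bromo-5-iodo-3-methoxybenzene
Product: 23 (3S,4R,5S)-5-[4-(benzyloxy)-3-bromo-5-methoxyphenyl]-3-{[4-(benzyloxy)-3-methoxyphenyl]methyl}-4-(hydroxymethyl)oxolan-3-ol, via oxolane-3-carbaldehyde 22 (not isolated)
Conditions: 21 (1.2 equiv), Pd(OAc)2 (5 mol%), n-Bu4NCl, NaHCO3, DMF, 40 °C; then MeOH, NaBH4, 0 °C
Reagents that add atoms: none
Why: The same hydroxyl-directed Heck arylation with relay to the aldehyde as in step 7 sets C2 and C3 of ring B from C4, and at 40 °C only the C–I bond of 21 should undergo oxidative addition, so the C–Br bond is kept for the biaryl coupling.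

**Step 14**
Reactants: 16 (3S,4R,5S)-5-[4-(benzyloxy)-3-methoxyphenyl]-3-{[4-(benzyloxy)-3-methoxy-5-(4,4,5,5-tetramethyl-1,3,2-dioxaborolan-2-yl)phenyl]methyl}-4-(hydroxymethyl)oxolan-3-ol; 23 (3S,4R,5S)-5-[4-(benzyloxy)-3-bromo-5-methoxyphenyl]-3-{[4-(benzyloxy)-3-methoxyphenyl]methyl}-4-(hydroxymethyl)oxolan-3-ol
Product: 24 tetra-O-benzyl ether of the target (all four phenols benzylated, rings A–F assembled)
Conditions: Pd(OAc)2 (5 mol%), SPhos (10 mol%), K3PO4, toluene/H2O (10:1), 60 °C
Reagents that add atoms: none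
Why: Suzuki–Miyaura coupling joins rings C and D, each partner has only one ortho substituent, which a dialkylbiarylphosphine–palladium catalyst should tolerate at moderate temperature, the four free hydroxyls need no protection, and no stereocentre is formed or touched (a biaryl with two ortho substituents has no stable axis).

**Step 15**
Reactants: 24 tetra-O-benzyl ether of the target
Product: 25 CNP0269573.1
Conditions: H2 (1 atm), 10% Pd/C, EtOAc/EtOH (1:1), rt, stopped at full debenzylation
Reagents that add atoms: none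
Why: Hydrogenolysis of the four aryl benzyl ethers over Pd/C is the fastest hydrogenolysis available in the molecule and should give the target if it is stopped before the benzylic C2–O1 bonds of rings B and E are attacked.

**Compound list**

1 | 2-(4-hydroxy-3-methoxyphenyl)acetic acid (homovanillic acid) | COc1cc(CC(=O)O)ccc1O | starting material
2 | 2-(3-bromo-4-hydroxy-5-methoxyphenyl)acetic acid | COc1cc(CC(=O)O)cc(Br)c1O | intermediate
3 | benzyl 2-[4-(benzyloxy)-3-bromo-5-methoxyphenyl]acetate | COc1cc(CC(=O)OCc2ccccc2)cc(Br)c1OCc1ccccc1 | intermediate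
4 | 2-[4-(benzyloxy)-3-bromo-5-methoxyphenyl]acetic acid | COc1cc(CC(=O)O)cc(Br)c1OCc1ccccc1 | intermediate
5 | 2-[4-(benzyloxy)-3-bromo-5-methoxyphenyl]acetyl chloride | COc1cc(CC(Cl)=O)cc(Br)c1OCc1ccccc1 | intermediate
6 | 1-[4-(benzyloxy)-3-bromo-5-methoxyphenyl]-3-diazopropan-2-one | COc1cc(CC(=O)C=[N+]=[N-])cc(Br)c1OCc1ccccc1 | intermediate
7 | 1-[4-(benzyloxy)-3-bromo-5-methoxyphenyl]-3-chloropropan-2-one | COc1cc(CC(=O)CCl)cc(Br)c1OCc1ccccc1 | intermediate
8 | sodium 3-ethoxy-3-oxoprop-1-en-1-olate (sodium enolate of ethyl formylacetate, enolate geometry not defined) | [Na+].[O-]C=CC(=O)OCC | starting material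
9 | ethyl (3S)-4-[4-(benzyloxy)-3-bromo-5-methoxyphenyl]-3-(chloromethyl)-2-formyl-3-hydroxybutanoate (C2 not defined, enolisable) | COc1cc(C[C@@](O)(CCl)C(C=O)C(=O)OCC)cc(Br)c1OCc1ccccc1 | intermediate
10 | ethyl (4S)-4-{[4-(benzyloxy)-3-bromo-5-methoxyphenyl]methyl}-4-hydroxy-4,5-dihydrofuran-3-carboxylate | COc1cc(C[C@@]2(O)COC=C2C(=O)OCC)cc(Br)c1OCc1ccccc1 | intermediate
11 | (3S)-3-{[4-(benzyloxy)-3-bromo-5-methoxyphenyl]methyl}-4-(hydroxymethyl)-2,3-dihydrofuran-3-ol | COc1cc(C[C@@]2(O)COC=C2CO)cc(Br)c1OCc1ccccc1 | intermediate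
12 | 4-iodo-2-methoxyphenol | COc1cc(I)ccc1O | starting material
13 | 1-(benzyloxy)-4-iodo-2-methoxybenzene | COc1cc(I)ccc1OCc1ccccc1 | intermediate
14 | (2S,3R,4S)-2-[4-(benzyloxy)-3-methoxyphenyl]-4-{[4-(benzyloxy)-3-bromo-5-methoxyphenyl]methyl}-4-hydroxyoxolane-3-carbaldehyde | COc1cc(C[C@@]2(O)CO[C@H](c3ccc(OCc4ccccc4)c(OC)c3)[C@H]2C=O)cc(Br)c1OCc1ccccc1 | intermediate
15 | (3S,4R,5S)-5-[4-(benzyloxy)-3-methoxyphenyl]-3-{[4-(benzyloxy)-3-bromo-5-methoxyphenyl]methyl}-4-(hydroxymethyl)oxolan-3-ol | COc1cc(C[C@@]2(O)CO[C@H](c3ccc(OCc4ccccc4)c(OC)c3)[C@H]2CO)cc(Br)c1OCc1ccccc1 | intermediate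
16 | (3S,4R,5S)-5-[4-(benzyloxy)-3-methoxyphenyl]-3-{[4-(benzyloxy)-3-methoxy-5-(4,4,5,5-tetramethyl-1,3,2-dioxaborolan-2-yl)phenyl]methyl}-4-(hydroxymethyl)oxolan-3-ol | COc1cc(C[C@@]2(O)CO[C@H](c3ccc(OCc4ccccc4)c(OC)c3)[C@H]2CO)cc(B2OC(C)(C)C(C)(C)O2)c1OCc1ccccc1 | intermediate
17 | ethyl (4S)-4-{[4-(benzyloxy)-3-methoxyphenyl]methyl}-4-hydroxy-4,5-dihydrofuran-3-carboxylate | COc1cc(C[C@@]2(O)COC=C2C(=O)OCC)ccc1OCc1ccccc1 | intermediate
18 | (3S)-3-{[4-(benzyloxy)-3-methoxyphenyl]methyl}-4-(hydroxymethyl)-2,3-dihydrofuran-3-ol | COc1cc(C[C@@]2(O)COC=C2CO)ccc1OCc1ccccc1 | intermediate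
19 | 2-bromo-6-methoxyphenol | COc1cccc(Br)c1O | starting material
20 | 2-bromo-4-iodo-6-methoxyphenol | COc1cc(I)cc(Br)c1O | intermediate
21 | 2-(benzyloxy)-1-bromo-5-iodo-3-methoxybenzene | COc1cc(I)cc(Br)c1OCc1ccccc1 | intermediate
22 | (2S,3R,4S)-2-[4-(benzyloxy)-3-bromo-5-methoxyphenyl]-4-{[4-(benzyloxy)-3-methoxyphenyl]methyl}-4-hydroxyoxolane-3-carbaldehyde | COc1cc(C[C@@]2(O)CO[C@H](c3cc(OC)c(OCc4ccccc4)c(Br)c3)[C@H]2C=O)ccc1OCc1ccccc1 | intermediate
23 | (3S,4R,5S)-5-[4-(benzyloxy)-3-bromo-5-methoxyphenyl]-3-{[4-(benzyloxy)-3-methoxyphenyl]methyl}-4-(hydroxymethyl)oxolan-3-ol | COc1cc(C[C@@]2(O)CO[C@H](c3cc(OC)c(OCc4ccccc4)c(Br)c3)[C@H]2CO)ccc1OCc1ccccc1 | intermediate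
24 | (3S,4R,5S)-5-{4-(benzyloxy)-3-[2-(benzyloxy)-5-{[(3S,4R,5S)-5-[4-(benzyloxy)-3-methoxyphenyl]-3-hydroxy-4-(hydroxymethyl)oxolan-3-yl]methyl}-3-methoxyphenyl]-5-methoxyphenyl}-3-{[4-(benzyloxy)-3-methoxyphenyl]methyl}-4-(hydroxymethyl)oxolan-3-ol | COc1cc(C[C@@]2(O)CO[C@H](c3cc(OC)c(OCc4ccccc4)c(-c4cc(C[C@@]5(O)CO[C@H](c6ccc(OCc7ccccc7)c(OC)c6)[C@H]5CO)cc(OC)c4OCc4ccccc4)c3)[C@H]2CO)ccc1OCc1ccccc1 | intermediate
25 | CNP0269573.1, (3S,4R,5S)-5-{4-hydroxy-3-[2-hydroxy-5-{[(3S,4R,5S)-3-hydroxy-5-(4-hydroxy-3-methoxyphenyl)-4-(hydroxymethyl)oxolan-3-yl]methyl}-3-methoxyphenyl]-5-methoxyphenyl}-3-[(4-hydroxy-3-methoxyphenyl)methyl]-4-(hydroxymethyl)oxolan-3-ol | COc1cc(C[C@@]2(O)CO[C@H](c3cc(OC)c(O)c(-c4cc(C[C@@]5(O)CO[C@H](c6ccc(O)c(OC)c6)[C@H]5CO)cc(OC)c4O)c3)[C@H]2CO)ccc1O | target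

**Step count and risks**

Total step count: 15. Longest linear sequence: 9 steps (steps 1, 2, 3, 4, 5, 7, 8, 14, 15; the branch through steps 9, 10 and 13 is equally long).

Steps most likely to fail:

1. Step 4 (bears the label). What may go wrong: too little facial discrimination of the ketone by the catalyst, a racemic background reaction through uncomplexed sodium enolate, direct C- or O-alkylation of the enolate at the CH2Cl carbon before the aldol step, or loss of water from the product to give the furan. Fallback: setting out from 7 and 8, the same buffered annulation is run with triethylamine in place of the chiral catalyst (the classical achiral interrupted Feist–Benary reaction), which should give the racemic dihydrofuran ester F1. This is resolved by preparative chromatography on a chiral stationary phase, and the (4S) enantiomer re-enters the route as 10.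

2. Step 7 (step 13 is the same operation on 18). What may go wrong: release of the free enol from palladium hydride followed by unselective tautomerisation, base-promoted epimerisation or retro-aldol opening of the β-hydroxy aldehyde before reduction, β-hydroxide elimination from the C3–palladium species, or aromatisation of 11 on handling. Fallback: setting out from 11, the primary hydroxyl is silylated (TBSCl, imidazole, DMF) to the silyl ether F2. Heck arylation with 13 under the conditions of step 7 then stops at the exocyclic silyl enol ether F3, with C2 set as before. Hydroxyl-directed hydrogenation with [Ir(cod)(PCy3)(py)]PF6 and H2 in CH2Cl2 delivers hydrogen to C3 from the face of the C4 hydroxyl and should give the silyl ether F4. Desilylation with n-Bu4NF in THF returns to the route at 15.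

3. Step 15. What may go wrong: over-reduction, in which the benzylic C2–O1 bonds of rings B and E are cleaved once the para-phenols are free, or acid-promoted opening of the oxolane and Friedel–Crafts closure onto the neighbouring arene on an acidic catalyst batch. Fallback: setting out from 24, the four aryl benzyl ethers are cleaved without hydrogen by BCl3 with pentamethylbenzene as cation scavenger in CH2Cl2 at −78 °C, a Lewis-acid dealkylation that returns directly to 25 and makes no new compound (F0).

**Further compounds**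

F1 | step 4 | racemic ethyl 4-{[4-(benzyloxy)-3-bromo-5-methoxyphenyl]methyl}-4-hydroxy-4,5-dihydrofuran-3-carboxylate | COc1cc(CC2(O)COC=C2C(=O)OCC)cc(Br)c1OCc1ccccc1
F2 | step 7 | (3S)-3-{[4-(benzyloxy)-3-bromo-5-methoxyphenyl]methyl}-4-({[tert-butyl(dimethyl)silyl]oxy}methyl)-2,3-dihydrofuran-3-ol | COc1cc(C[C@@]2(O)COC=C2CO[Si](C)(C)C(C)(C)C)cc(Br)c1OCc1ccccc1
F3 | step 7 | (3S,5R)-5-[4-(benzyloxy)-3-methoxyphenyl]-3-{[4-(benzyloxy)-3-bromo-5-methoxyphenyl]methyl}-4-({[tert-butyl(dimethyl)silyl]oxy}methylidene)oxolan-3-ol (alkene geometry not defined) | COc1cc(C[C@@]2(O)CO[C@H](c3ccc(OCc4ccccc4)c(OC)c3)C2=CO[Si](C)(C)C(C)(C)C)cc(Br)c1OCc1ccccc1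
F4 | step 7 | (3S,4R,5S)-5-[4-(benzyloxy)-3-methoxyphenyl]-3-{[4-(benzyloxy)-3-bromo-5-methoxyphenyl]methyl}-4-({[tert-butyl(dimethyl)silyl]oxy}methyl)oxolan-3-ol | COc1cc(C[C@@]2(O)CO[C@H](c3ccc(OCc4ccccc4)c(OC)c3)[C@H]2CO[Si](C)(C)C(C)(C)C)cc(Br)c1OCc1ccccc1
F0 | step 15 | none | none
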